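**Retrosynthetic overview**

1. Feature: ten hydroxyls (A C2 and C6; B, C and E C3 and C5, each ortho to the crowded ether carbon A C1, B C4, C C4, E C4; D C3 and C5, para and ortho to D C6) sit exactly where a formyl group activates fluoride displacement at that ether carbon, so each is carried as a formyl group.
2. Target ⇐ BBr3 cleavage of five methyl ethers (A C4, D C4, F C3 to C5) ⇐ decaphenol ⇐ tenfold Dakin (Baeyer–Villiger) oxidation of the hexamer decaaldehyde.
3. Decaaldehyde ⇐ five SNAr ether bonds made one after another from the ring F end (F–E, E–D, D–C, C–B, B–A). The growing chain is the phenoxide and each new ring is a fluoro-diformyl arene whose far oxygen is an allyl ether (methyl for ring A), freed by palladium catalysis before the next coupling.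
4. Blocks ⇐ 4-fluorophenol (rings E, C, B, A) and 2-fluoro-4-methoxyphenol (ring D). The formyl groups enter by lithiation next to fluorine on silyl ethers, because electrophilic formylation of a fluorophenol would go ortho to the hydroxyl, the wrong carbons.
5. No ring is formed: all six benzene rings are bought and joined in the order F, E, D, C, B, A. The target has no stereocentre.

Key step: step 20

Remark on the chemistry: acid is kept away from every compound in which electron-rich ring F sits beside a formyl group of ring E (risk of Friedel–Crafts closure to a xanthene), so the chain oxygen is masked as an allyl ether removed under neutral conditions.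
Remark on the chemistry: organolithium and lithium amino alkoxide species formed in the flask are numbered; the amino alkoxide carbon is a transient racemic stereocentre.

**Route**

Step 1
Reactants: 1 4-fluorophenol
Product: 2 (4-fluorophenoxy)triisopropylsilane
Conditions: TIPSCl, imidazole, DMF, rt
Reagents that add atoms: chlorotriisopropylsilane, CC(C)[Si](Cl)(C(C)C)C(C)C
Why: O-silylation of a phenol; the bulky, non-coordinating silyl ether removes the acidic proton and shields both positions next to oxygen, so that fluorine alone steers the lithiations that follow.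

Step 2
Reactants: 2 (4-fluorophenoxy)triisopropylsilane
Product: 4 2-fluoro-5-(triisopropylsilyloxy)benzaldehyde, via aryllithium 3 (not isolated)
Conditions: s-BuLi, TMEDA, THF, −78 °C; DMF, −78 → 0 °C; aq. NH4Cl
Reagents that add atoms: N,N-dimethylformamide, CN(C)C=O
Why: Directed ortho-metalation, in which fluorine acidifies the neighbouring C–H and the silyloxy group blocks its own ortho positions, should place lithium next to fluorine, and DMF then formylates the aryllithium.

Step 3
Reactants: 4 2-fluoro-5-(triisopropylsilyloxy)benzaldehyde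
Product: 7 2-fluoro-5-(triisopropylsilyloxy)benzene-1,3-dicarbaldehyde, via lithium amino alkoxide 5 (not isolated), via ring-lithiated amino alkoxide 6 (not isolated)
Conditions: LiN(CH2CH2)2NMe (from 1-methylpiperazine, n-BuLi), THF, −78 °C; s-BuLi, TMEDA, −78 °C; DMF; aq. NH4Cl
Reagents that add atoms: N,N-dimethylformamide, CN(C)C=O
Why: The aldehyde is masked in the flask as an α-amino alkoxide, a weak director, so a second fluorine-directed ortho-metalation should take the only remaining C–H next to fluorine before DMF formylation, with −78 °C held to keep the ortho-fluoro aryllithium from losing LiF.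

Step 4
Reactants: 7 2-fluoro-5-(triisopropylsilyloxy)benzene-1,3-dicarbaldehyde
Product: 8 2-fluoro-5-(prop-2-enyloxy)benzene-1,3-dicarbaldehyde
Conditions: CsF, allyl bromide (excess), DMF, 0 °C → rt
Reagents that add atoms: allyl bromide, C=CCBr
Why: Fluoride-induced desilylation with Williamson O-allylation in the same flask; the phenoxide, whose own C–F is deactivated by the para oxide, should be trapped by excess allyl bromide before it can attack an activated aryl fluoride.

Step 5
Reactants: 7 2-fluoro-5-(triisopropylsilyloxy)benzene-1,3-dicarbaldehyde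
Product: 9 2-fluoro-5-methoxybenzene-1,3-dicarbaldehyde
Conditions: CsF, MeI (excess), DMF, 0 °C → rt
Reagents that add atoms: iodomethane, CI
Why: The same desilylative Williamson etherification with MeI should give the ring A block, whose methoxy group stays until the last step.

Step 6
Reactants: 10 2-fluoro-4-methoxyphenol
Product: 11 (2-fluoro-4-methoxyphenoxy)triisopropylsilane
Conditions: TIPSCl, imidazole, DMF, rt
Reagents that add atoms: chlorotriisopropylsilane, CC(C)[Si](Cl)(C(C)C)C(C)C
Why: O-silylation of the phenol, which protects the oxygen that later becomes D C1–O and shields the C–H next to it.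

Step 7
Reactants: 11 (2-fluoro-4-methoxyphenoxy)triisopropylsilane
Product: 12 (5-bromo-2-fluoro-4-methoxyphenoxy)triisopropylsilane
Conditions: NBS, MeCN, 0 °C → rt
Reagents that add atoms: N-bromosuccinimide, O=C1CCC(=O)N1Br
Why: Electrophilic aromatic bromination should enter ortho to methoxy and para to fluorine, the most activated open carbon, since the C–H between F and OMe is crowded and the one next to the silyloxy group is shielded and meta to methoxy.

Step 8
Reactants: 12 (5-bromo-2-fluoro-4-methoxyphenoxy)triisopropylsilane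
Product: 14 4-fluoro-2-methoxy-5-(triisopropylsilyloxy)benzaldehyde, via aryllithium 13 (not isolated)
Conditions: n-BuLi, THF, −78 °C; DMF; aq. NH4Cl
Reagents that add atoms: N,N-dimethylformamide, CN(C)C=O
Why: Bromine–lithium exchange is faster than any deprotonation at −78 °C, and the aryllithium is formylated by DMF.

Step 9
Reactants: 14 4-fluoro-2-methoxy-5-(triisopropylsilyloxy)benzaldehyde
Product: 17 4-fluoro-2-methoxy-5-(triisopropylsilyloxy)benzene-1,3-dicarbaldehyde, via lithium amino alkoxide 15 (not isolated), via ring-lithiated amino alkoxide 16 (not isolated)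
Conditions: LiN(CH2CH2)2NMe (from 1-methylpiperazine, n-BuLi), THF, −78 °C; n-BuLi, −78 °C; DMF; aq. NH4Cl
Reagents that add atoms: N,N-dimethylformamide, CN(C)C=O
Why: With the aldehyde masked in the flask as its α-amino alkoxide, directed ortho-metalation should take the C–H flanked by fluorine and methoxy, the most acidic site of the ring, and DMF formylates it.

Step 10
Reactants: 17 4-fluoro-2-methoxy-5-(triisopropylsilyloxy)benzene-1,3-dicarbaldehyde
Product: 18 4-fluoro-2-methoxy-5-(prop-2-enyloxy)benzene-1,3-dicarbaldehyde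
Conditions: CsF, allyl bromide (excess), DMF, 0 °C → rt
Reagents that add atoms: allyl bromide, C=CCBr
Why: Desilylative Williamson O-allylation as in step 4; the phenoxide lies ortho to its own fluorine and so deactivates it while excess allyl bromide captures the oxygen.

Step 11
Reactants: 19 3,4,5-trimethoxyphenol; 8 2-fluoro-5-(prop-2-enyloxy)benzene-1,3-dicarbaldehyde
Product: 20 5-(prop-2-enyloxy)-2-(3,4,5-trimethoxyphenoxy)benzene-1,3-dicarbaldehyde
Conditions: K2CO3, DMF, rt, argon
Reagents that add atoms: none
Why: SNAr, in which the phenoxide adds to the fluorine-bearing carbon activated by two ortho formyl groups (Meisenheimer adduct) and fluoride leaves, should form the F–O–E ether at E C4.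

Step 12
Reactants: 20 5-(prop-2-enyloxy)-2-(3,4,5-trimethoxyphenoxy)benzene-1,3-dicarbaldehyde
Product: 21 5-hydroxy-2-(3,4,5-trimethoxyphenoxy)benzene-1,3-dicarbaldehyde
Conditions: Pd(PPh3)4 (cat.), TolSO2Na, THF–MeOH, rt; aq. NH4Cl
Reagents that add atoms: none
Why: Tsuji–Trost deallylation, in which zerovalent palladium ionises the allyl aryl ether to a π-allyl complex and the phenoxide and the sulfinate takes the allyl group, should free E C1–OH under neutral conditions that spare the formyl groups and keep acid away from ring F.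

Step 13
Reactants: 21 5-hydroxy-2-(3,4,5-trimethoxyphenoxy)benzene-1,3-dicarbaldehyde; 18 4-fluoro-2-methoxy-5-(prop-2-enyloxy)benzene-1,3-dicarbaldehyde
Product: 22 trimer allyl ether 4-[3,5-diformyl-4-(3,4,5-trimethoxyphenoxy)phenoxy]-2-methoxy-5-(prop-2-enyloxy)benzene-1,3-dicarbaldehyde
Conditions: Cs2CO3, DMF, rt → 40 °C, argon
Reagents that add atoms: none
Why: SNAr at D C6, whose fluoride is activated by the ortho formyl group at D C5 and the para formyl group at D C3, should form the E–O–D ether much faster than any attack at the methoxy- or aryloxy-bearing carbons.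

Step 14
Reactants: 22 trimer allyl ether
Product: 23 trimer phenol (22 with OH in place of the allyloxy group at D C1)
Conditions: Pd(PPh3)4 (cat.), TolSO2Na, THF–MeOH, rt; aq. NH4Cl
Reagents that add atoms: none
Why: Tsuji–Trost deallylation as in step 12 should free D C1–OH without touching four formyl groups or the methyl ethers.

Step 15
Reactants: 23 trimer phenol; 8 2-fluoro-5-(prop-2-enyloxy)benzene-1,3-dicarbaldehyde
Product: 24 tetramer allyl ether (rings F, E, D, C; allyloxy at C C1; six formyl groups)
Conditions: Cs2CO3, DMF, rt → 40 °C, argon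
Reagents that add atoms: none
Why: SNAr of the D C1 phenoxide on the doubly formyl-activated fluoride of 8 should form the D–O–C ether at C C4, fluoride being a far better leaving group than any aryloxide already in the chain.

Step 16
Reactants: 24 tetramer allyl ether
Product: 25 tetramer phenol (OH at C C1)
Conditions: Pd(PPh3)4 (cat.), TolSO2Na, THF–MeOH, rt; aq. NH4Cl
Reagents that add atoms: none
Why: Tsuji–Trost deallylation as in step 12.

Step 17
Reactants: 25 tetramer phenol; 8 2-fluoro-5-(prop-2-enyloxy)benzene-1,3-dicarbaldehyde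
Product: 26 pentamer allyl ether (rings F, E, D, C, B; allyloxy at B C1; eight formyl groups)
Conditions: Cs2CO3, DMF, rt → 40 °C, argon
Reagents that add atoms: none
Why: SNAr of the unhindered C C1 phenoxide on 8 should form the C–O–B ether at B C4.

Step 18
Reactants: 26 pentamer allyl ether
Product: 27 pentamer phenol (OH at B C1)
Conditions: Pd(PPh3)4 (cat.), TolSO2Na, THF–MeOH, rt; aq. NH4Cl
Reagents that add atoms: none
Why: Tsuji–Trost deallylation as in step 12.

Step 19
Reactants: 27 pentamer phenol; 9 2-fluoro-5-methoxybenzene-1,3-dicarbaldehyde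
Product: 28 hexamer decaaldehyde
Conditions: Cs2CO3, DMF, rt → 40 °C, argon
Reagents that add atoms: none
Why: SNAr of the B C1 phenoxide on the methoxy block should form the last ether, B–O–A at A C1, and complete the chain with two formyl groups on each of rings A to E.

Step 20
Reactants: 28 hexamer decaaldehyde
Product: 30 hexamer decaphenol pentamethyl ether, via decaformate 29 (not isolated)
Conditions: mCPBA (excess), CH2Cl2, 0 → 40 °C; aq. Na2S2O3/NaHCO3 wash; K2CO3, MeOH, argon, rt; dilute HCl
Reagents that add atoms: 3-chloroperoxybenzoic acid, OOC(=O)c1cccc(Cl)c1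
Why: Each formyl carbon adds the peracid to give a Criegee adduct whose aryl group migrates to oxygen with loss of 3-chlorobenzoate, so that ten aryl formates (29) form and are then cleaved by methanolysis to the phenols. The closest known reaction type is the Baeyer–Villiger (Dakin-type) oxidation of 2-alkoxy- and 2-aryloxybenzaldehydes to phenols, as used after fluoride displacement on fluorobenzaldehydes in diaryl ether synthesis, run here at ten sites of one molecule. No ring is closed and no stereocentre is formed. The step needs aryl migration to beat hydride migration at all ten sites, and this should be secured by the ether oxygen ortho to every formyl-bearing carbon (A C1, B C4, C C4, E C4, and D C4 with D C6), helped by the fact that each formate formed makes its ring richer for the second oxidation. Excess peracid is removed before the formates are cleaved, so that the free electron-rich phenols never meet the oxidant, and the methanolysis is run under argon.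

Step 21
Reactants: 30 hexamer decaphenol pentamethyl ether
Product: 31 CNP0175585.0
Conditions: BBr3 (excess), CH2Cl2, −78 °C → rt, argon; H2O
Reagents that add atoms: none
Why: Lewis acid ether cleavage, in which BBr3 coordinates each methoxy oxygen and bromide removes the methyl group, should free the five remaining hydroxyls (A C4, D C4, F C3, C4, C5) while the diaryl ether bonds stay intact.

**Compound list**

1 | 4-fluorophenol | Oc1ccc(F)cc1 | starting material
2 | (4-fluorophenoxy)triisopropylsilane | CC(C)[Si](C(C)C)(C(C)C)Oc1ccc(F)cc1 | intermediate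
3 | [2-fluoro-5-(triisopropylsilyloxy)phenyl]lithium | CC(C)[Si](C(C)C)(C(C)C)Oc1ccc(F)c([Li])c1 | intermediate (not isolated)
4 | 2-fluoro-5-(triisopropylsilyloxy)benzaldehyde | CC(C)[Si](C(C)C)(C(C)C)Oc1ccc(F)c(C=O)c1 | intermediate
5 | lithium [2-fluoro-5-(triisopropylsilyloxy)phenyl](4-methylpiperazin-1-yl)methanolate (racemic) | CC(C)[Si](C(C)C)(C(C)C)Oc1ccc(F)c(C(O[Li])N2CCN(C)CC2)c1 | intermediate (not isolated)
6 | 3-lithio derivative of 5 (lithium next to fluorine) | CC(C)[Si](C(C)C)(C(C)C)Oc1cc([Li])c(F)c(C(O[Li])N2CCN(C)CC2)c1 | intermediate (not isolated)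
7 | 2-fluoro-5-(triisopropylsilyloxy)benzene-1,3-dicarbaldehyde | CC(C)[Si](C(C)C)(C(C)C)Oc1cc(C=O)c(F)c(C=O)c1 | intermediate
8 | 2-fluoro-5-(prop-2-enyloxy)benzene-1,3-dicarbaldehyde (block for rings E, C, B) | C=CCOc1cc(C=O)c(F)c(C=O)c1 | intermediate
9 | 2-fluoro-5-methoxybenzene-1,3-dicarbaldehyde (block for ring A) | COc1cc(C=O)c(F)c(C=O)c1 | intermediate
10 | 2-fluoro-4-methoxyphenol | COc1ccc(O)c(F)c1 | starting material
11 | (2-fluoro-4-methoxyphenoxy)triisopropylsilane | COc1ccc(O[Si](C(C)C)(C(C)C)C(C)C)c(F)c1 | intermediate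
12 | (5-bromo-2-fluoro-4-methoxyphenoxy)triisopropylsilane | COc1cc(F)c(O[Si](C(C)C)(C(C)C)C(C)C)cc1Br | intermediate
13 | [4-fluoro-2-methoxy-5-(triisopropylsilyloxy)phenyl]lithium | COc1cc(F)c(O[Si](C(C)C)(C(C)C)C(C)C)cc1[Li] | intermediate (not isolated)
14 | 4-fluoro-2-methoxy-5-(triisopropylsilyloxy)benzaldehyde | COc1cc(F)c(O[Si](C(C)C)(C(C)C)C(C)C)cc1C=O | intermediate
15 | lithium [4-fluoro-2-methoxy-5-(triisopropylsilyloxy)phenyl](4-methylpiperazin-1-yl)methanolate (racemic) | COc1cc(F)c(O[Si](C(C)C)(C(C)C)C(C)C)cc1C(O[Li])N1CCN(C)CC1 | intermediate (not isolated)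
16 | 3-lithio derivative of 15 (lithium between F and OMe) | COc1c([Li])c(F)c(O[Si](C(C)C)(C(C)C)C(C)C)cc1C(O[Li])N1CCN(C)CC1 | intermediate (not isolated)
17 | 4-fluoro-2-methoxy-5-(triisopropylsilyloxy)benzene-1,3-dicarbaldehyde | COc1c(C=O)c(F)c(O[Si](C(C)C)(C(C)C)C(C)C)cc1C=O | intermediate
18 | 4-fluoro-2-methoxy-5-(prop-2-enyloxy)benzene-1,3-dicarbaldehyde (block for ring D) | COc1c(C=O)c(F)c(OCC=C)cc1C=O | intermediate
19 | 3,4,5-trimethoxyphenol | COc1cc(O)cc(OC)c1OC | starting material
20 | 5-(prop-2-enyloxy)-2-(3,4,5-trimethoxyphenoxy)benzene-1,3-dicarbaldehyde (rings F, E) | COc1cc(Oc2c(C=O)cc(OCC=C)cc2C=O)cc(OC)c1OC | intermediate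
21 | 5-hydroxy-2-(3,4,5-trimethoxyphenoxy)benzene-1,3-dicarbaldehyde | COc1cc(Oc2c(C=O)cc(O)cc2C=O)cc(OC)c1OC | intermediate
22 | trimer allyl ether, 4-[3,5-diformyl-4-(3,4,5-trimethoxyphenoxy)phenoxy]-2-methoxy-5-(prop-2-enyloxy)benzene-1,3-dicarbaldehyde | COc1cc(Oc2c(C=O)cc(Oc3c(OCC=C)cc(C=O)c(OC)c3C=O)cc2C=O)cc(OC)c1OC | intermediate
23 | trimer phenol (OH at D C1) | COc1cc(Oc2c(C=O)cc(Oc3c(O)cc(C=O)c(OC)c3C=O)cc2C=O)cc(OC)c1OC | intermediate
24 | tetramer allyl ether (rings F, E, D, C; allyloxy at C C1; six formyl groups) | COc1cc(Oc2c(C=O)cc(Oc3c(Oc4c(C=O)cc(OCC=C)cc4C=O)cc(C=O)c(OC)c3C=O)cc2C=O)cc(OC)c1OC | intermediate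
25 | tetramer phenol (OH at C C1) | COc1cc(Oc2c(C=O)cc(Oc3c(Oc4c(C=O)cc(O)cc4C=O)cc(C=O)c(OC)c3C=O)cc2C=O)cc(OC)c1OC | intermediate
26 | pentamer allyl ether (rings F to B; allyloxy at B C1; eight formyl groups) | COc1cc(Oc2c(C=O)cc(Oc3c(Oc4c(C=O)cc(Oc5c(C=O)cc(OCC=C)cc5C=O)cc4C=O)cc(C=O)c(OC)c3C=O)cc2C=O)cc(OC)c1OC | intermediate
27 | pentamer phenol (OH at B C1) | COc1cc(Oc2c(C=O)cc(Oc3c(Oc4c(C=O)cc(Oc5c(C=O)cc(O)cc5C=O)cc4C=O)cc(C=O)c(OC)c3C=O)cc2C=O)cc(OC)c1OC | intermediate
28 | hexamer decaaldehyde (two formyl groups on each of rings A to E; methoxy at A C4, D C4, F C3, C4, C5) | COc1cc(C=O)c(Oc2cc(C=O)c(Oc3cc(C=O)c(Oc4cc(C=O)c(OC)c(C=O)c4Oc4cc(C=O)c(Oc5cc(OC)c(OC)c(OC)c5)c(C=O)c4)c(C=O)c3)c(C=O)c2)c(C=O)c1 | intermediate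
29 | hexamer decaformate (OCHO in place of each formyl group of 28) | COc1cc(OC=O)c(Oc2cc(OC=O)c(Oc3cc(OC=O)c(Oc4cc(OC=O)c(OC)c(OC=O)c4Oc4cc(OC=O)c(Oc5cc(OC)c(OC)c(OC)c5)c(OC=O)c4)c(OC=O)c3)c(OC=O)c2)c(OC=O)c1 | intermediate (not isolated)
30 | hexamer decaphenol pentamethyl ether (OH in place of each formyl group of 28) | COc1cc(O)c(Oc2cc(O)c(Oc3cc(O)c(Oc4cc(O)c(OC)c(O)c4Oc4cc(O)c(Oc5cc(OC)c(OC)c(OC)c5)c(O)c4)c(O)c3)c(O)c2)c(O)c1 | intermediate
31 | CNP0175585.0 | Oc1cc(O)c(Oc2cc(O)c(Oc3cc(O)c(Oc4cc(O)c(O)c(O)c4Oc4cc(O)c(Oc5cc(O)c(O)c(O)c5)c(O)c4)c(O)c3)c(O)c2)c(O)c1 | target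

**Totals**

Total step count: 21. Longest linear sequence: 15 steps (steps 1 to 4, then 11 to 21).

**Steps most likely to fail**

1. Step 20. Hydride may migrate in place of aryl at some of the ten sites, which gives carboxylic acids, and a single such event spoils the product. Ring F may also be hydroxylated by excess peracid. Fallback, setting out from 28 and returning at 30: MeMgBr in THF at −78 °C should add to all ten formyl groups to give the deca(1-hydroxyethyl) compound F1 as a mixture of diastereomers. Dess–Martin periodinane should oxidise it to the decaacetyl compound F2, in which these stereocentres are gone. Baeyer–Villiger oxidation of F2 with mCPBA in CH2Cl2 at reflux, where aryl competes only with methyl and no hydride can migrate, should give the decaacetate F3. K2CO3 in MeOH under argon should cleave the acetates to 30.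

2. Step 15. The coupling may be slow, because the D C1 phenoxide has an aryloxy group beside it and must attack a carbon between two formyl groups. Meanwhile phenoxide may exchange with aryloxide at the internal ether carbons E C4 and D C6, which the formyl groups keep activated, and this scrambles the chain. The same exchange threatens steps 17 and 19. Fallback, setting out from 23 and returning at 24: NaBH4 in THF–MeOH should reduce the four formyl groups to hydroxymethyl groups and give the tetrakis(hydroxymethyl) phenol F4, whose ether carbons are no longer activated and whose phenoxide is more nucleophilic. Coupling of F4 with 8 (Cs2CO3, DMF, rt) should give the allyl ether F5, in which only the new ring C carries formyl groups. MnO2 in CH2Cl2 should oxidise the four benzylic alcohols back to aldehydes and give 24.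

3. Step 3. Deprotonation may occur at a carbon other than C3, the base may attack the masked aldehyde, or the ortho-fluoro aryllithium may lose LiF to an aryne if the temperature drifts. Fallback, setting out from 4 and returning at 7: ethylene glycol with TsOH (cat.) in toluene under water removal should give the dioxolane F6, so that a purified acetal with fluorine as its only directing group enters the lithiation. s-BuLi and TMEDA at −78 °C followed by DMF should give the dioxolane aldehyde F7. 1 M HCl in THF at rt should hydrolyse the acetal to 7 without loss of the aryl silyl ether.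

**Further compounds**

F1 | step 20 | hexamer deca(1-hydroxyethyl) compound (CH(OH)CH3 in place of each formyl group of 28; mixture of diastereomers) | COc1cc(C(C)O)c(Oc2cc(C(C)O)c(Oc3cc(C(C)O)c(Oc4cc(C(C)O)c(OC)c(C(C)O)c4Oc4cc(C(C)O)c(Oc5cc(OC)c(OC)c(OC)c5)c(C(C)O)c4)c(C(C)O)c3)c(C(C)O)c2)c(C(C)O)c1
F2 | step 20 | hexamer decaacetyl compound (acetyl in place of each formyl group of 28) | COc1cc(C(C)=O)c(Oc2cc(C(C)=O)c(Oc3cc(C(C)=O)c(Oc4cc(C(C)=O)c(OC)c(C(C)=O)c4Oc4cc(C(C)=O)c(Oc5cc(OC)c(OC)c(OC)c5)c(C(C)=O)c4)c(C(C)=O)c3)c(C(C)=O)c2)c(C(C)=O)c1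
F3 | step 20 | hexamer decaacetate (acetoxy in place of each formyl group of 28) | COc1cc(OC(C)=O)c(Oc2cc(OC(C)=O)c(Oc3cc(OC(C)=O)c(Oc4cc(OC(C)=O)c(OC)c(OC(C)=O)c4Oc4cc(OC(C)=O)c(Oc5cc(OC)c(OC)c(OC)c5)c(OC(C)=O)c4)c(OC(C)=O)c3)c(OC(C)=O)c2)c(OC(C)=O)c1
F4 | step 15 | trimer tetrakis(hydroxymethyl) phenol (CH2OH in place of each formyl group of 23) | COc1cc(Oc2c(CO)cc(Oc3c(O)cc(CO)c(OC)c3CO)cc2CO)cc(OC)c1OC
F5 | step 15 | tetramer allyl ether with four hydroxymethyl groups on rings E and D and two formyl groups on ring C | COc1cc(Oc2c(CO)cc(Oc3c(Oc4c(C=O)cc(OCC=C)cc4C=O)cc(CO)c(OC)c3CO)cc2CO)cc(OC)c1OC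
F6 | step 3 | 2-[2-fluoro-5-(triisopropylsilyloxy)phenyl]-1,3-dioxolane | CC(C)[Si](C(C)C)(C(C)C)Oc1ccc(F)c(C2OCCO2)c1
F7 | step 3 | 3-(1,3-dioxolan-2-yl)-2-fluoro-5-(triisopropylsilyloxy)benzaldehyde | CC(C)[Si](C(C)C)(C(C)C)Oc1cc(C=O)c(F)c(C2OCCO2)c1
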